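## Structural features

The target is a cembrane, a 14-membered carbocycle C1–C14. C1 carries the isopropylidene group C15(C16,C17), C2 is the ketone, and C3–C4 is the epoxide with C18 on C4. C8 carries C19, and C12 carries C20 and the acetate.

An oxygen bridge from C6 to C9 turns C6–C7–C8–C9 into a tetrahydrofuran, so the core is a 15-oxabicyclo[10.2.1]pentadecane with an sp2 bridgehead. The C9=C10 bond is exocyclic to the five-membered ring, endocyclic in the 14-membered ring, and a Z enol ether (C11 cis to O, C8–C9=C10–C11 transoid).

The stereocentres fall into three groups. C3/C4 are adjacent and form a trans epoxide derived from an E alkene. C6/C8 are 1,3-trans across the tetrahydrofuran, and C4/C6 are also 1,3-related. The quaternary C12 is isolated, with three atoms between it and C8.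

Several groups are fragile:
- The enol ether hydrolyses with acid, or migrates to endocyclic C8=C9 with loss of C8.
- The α,β-epoxy ketone is sensitive to base, nucleophiles and reductants.
- The tertiary acetate is prone to hydrolysis and ionisation.
- The twisted tetrasubstituted enone can deconjugate.

The real difficulty is to place C9=C10 in the right position and geometry inside the macrocycle. It must also be made late enough to escape every acidic or electrophilic step, and the remote C12 centre must be tied to the others.

The key step exploits the fact that C9, the anomeric carbon of the ring O/C6–C9, and C10 are the two ends of one double bond of the 14-membered ring. A sulfur atom placed between them gives a 15-membered 2-tetrahydrofuranyl alkyl sulfone that marks exactly this bond and can be extruded.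

## Logic of the disconnections

**33 ⇒ 32 ⇒ 31 ⇒ 30.** Three changes are made going backwards. The acetyl–O bond at C12 is cut, C1=C15 is moved back to C15=C16, and C2=O is taken back to the carbinol. This keeps the acetate and the cross-conjugated epoxy enone, both intolerant of strong base, out of the key step. It also makes C1 and C2 throw-away centres. The forward steps must be non-acidic and must converge all C1/C2 isomers.

**30 ⇒ 29 ⇒ 26 (key).** C9=C10 is cut and SO2 is inserted between the two carbons. The bridged 14-membered enol ether becomes a 15-membered sulfone that is stable to acid and oxidants. The positional (exo/endo) problem disappears because sulfur defines the two alkene carbons. The forward step must extrude SO2 under basic conditions, give the Z isomer, and leave the epoxide and C8 untouched.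

**26 ⇒ 25 ⇒ 23.** C1–C2 is cut. It is the only ring bond whose two ends are both destined to become sp2, so no stereocontrol is needed. This opens the ring to a chain with an aldehyde at C2 and an allyl donor C1–C15–C16. The forward closure must tolerate a sulfone, an epoxy aldehyde and a free tertiary alcohol.

**23 ⇒ 22 ⇒ 21 ⇒ 20.** These are functional-group changes only. The aldehyde goes back to the silyl ether, and the allylic chloride goes back to the intact prenyl terminus. The gain is that the prenyl alkene of the chiral-pool half serves as a latent C1 nucleophile. Chlorination must come after sulfur is fully oxidised and before the enol ether exists.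

**20 ⇒ 19 ⇒ 12 + 18.** The C9–S bond is cut. The molecule falls into two C10-sized halves joined by a thioacetalisation, one of the easiest heteroatom unions. It requires conditions under which the lactol ionises and the epoxide does not.

**18 ⇒ 17 ⇒ 16 ⇒ 14 ⇒ 13.** The C10–S and C10–O bonds are cut. All ten carbons C10–C14, C1, C15–C17 and C20, together with the C12 stereocentre, map onto 13. The only demand is chemoselective anti-Markovnikov functionalisation of the vinyl group.

**12 ⇒ 11 ⇒ 9.** The C8–C19 bond is cut. C8 is relayed from C6 by alkylation of the lactone enolate anti to the side chain, which gives the trans relationship the target needs.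

**9 ⇒ 7 ⇒ 5.** C7=C8 (olefination) and C6–O (α-oxygenation of an aldehyde) are cut. C6 is set by a catalyst, independently of the epoxide, and C8/C9 arrive as a two-carbon phosphonate.

**5 ⇒ 3 ⇒ 2 ⇒ 1.** The C7 carbonyl goes back to the terminal alkene, and the epoxide goes back to the E-allylic alcohol. C3 and C4 are set together by reagent control on an achiral commodity terpene.

## Other disconnections considered

**Alternative 1:** (the first idea) cut O–C9.
- *Forward key step:* a gold(I)-catalysed 5-exo-dig cycloisomerisation of the 14-membered cycloalkynol A1. Anti oxyauration and protodeauration would give the Z enol ether. The ring of A1 would be closed at C1–C2 or by alkyne metathesis.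
- *Structure:* the C10–C11 bond of A1 lies next to the quaternary C12, so an acetylide can be attached only by opening an enantiopure 2,2-disubstituted epoxide. The ten carbons of 13 cannot be used as they stand. C8 becomes a propargylic centre that needs its own asymmetric step.
- *Mechanism:* the choice between 5-exo and 6-endo attack would depend on a transannular geometry that cannot be set from outside. The carbophilic Lewis acid and the proton it releases are also the catalysts for migration of the double bond to C8=C9.
- *Step economy:* two alkyne termini, a protecting group on C6–OH and a separate route to C12 are estimated to cost more steps than steps 8–13 and 19.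

**Alternative 2:** cut C9–C10 with C9 as a carbonyl carbon.
- *Forward key step:* the organolithium A2 (from 16) would add to lactone 11 to give the hemiketal A3, which would then be dehydrated.
- *Mechanism:* dehydration runs through the oxocarbenium ion, which can lose a proton from C10 or from C8. Loss from C8 leads to the more substituted endocyclic isomer and erases C8. Nothing in A3 biases this choice or the E/Z geometry.
- *Structure:* the enol ether would exist before the prenyl terminus is functionalised, and it cannot survive an electrophilic chlorination.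
- *Comparison:* the sulfone route costs the same number of operations but fixes the position of the double bond by mechanism.

**Alternative 3:** cut C1–C2 in the biomimetic sense.
- *Forward key step:* the acid chloride A4 would be ionised with SnCl4. The prenyl alkene would attack the acylium ion to close the 14-membered ring as the β-chloro ketone A5, and E1cB loss of HCl would give the isopropylidene ketone.
- *Ground against it:* this handles the enone elegantly, but the Lewis acid excludes the enol ether, the epoxide and probably the tertiary acetate.
- *Consequences:* the enol ether would have to be masked as an alkyne, which brings back the problems of Alternative 1. The epoxide would have to be introduced last by nucleophilic epoxidation of a cross-conjugated dienone. Only the unknown ring conformation would then control the C3/C4 facial selectivity relative to C6.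

Key step: step 19

Remark (numbering): the cembrane numbering of the target given above is used for all intermediates.

Remark (assumption): centres that are erased later (C9 in 12 and 19–28, C1 in 21–31, C2 in 25–30, C10 in 27 and 28) are carried as mixtures and written without descriptor in the SMILES. Commercial 13 is taken as enantiopure.

## Steps

Step 1
Reactants: 1 geraniol, (2E)-3,7-dimethylocta-2,6-dien-1-ol
Product: 2 (2S,3S)-2,3-epoxygeraniol
Conditions: Ti(OiPr)4 (5 mol %), L-(+)-diethyl tartrate (7 mol %), t-BuOOH, 4 Å MS, CH2Cl2, −20 °C
Reagents that add atoms: tert-butyl hydroperoxide, CC(C)(C)OO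
Why: Katsuki–Sharpless asymmetric epoxidation: only the allylic alcohol alkene binds to titanium, so the remote trisubstituted alkene is left, and the L-(+)-tartrate complex delivers oxygen to the face that gives the (2S,3S)-epoxide; C3 and C4 of the target are set together by the reagent, trans because the alkene is E.

Step 2
Reactants: 2 (2S,3S)-2,3-epoxygeraniol
Product: 3 tert-butyldimethylsilyl ether of 2
Conditions: TBSCl, imidazole, CH2Cl2, 0 °C to rt
Reagents that add atoms: tert-butyldimethylsilyl chloride, CC(C)(C)[Si](C)(C)Cl
Why: Standard silylation of a primary alcohol; the ether blocks alkoxide-directed hydride opening and Payne migration of the epoxide in steps 6 and 7.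

Step 3
Reactants: 3 tert-butyldimethylsilyl ether of 2
Product: 5 3-[(2S,3S)-3-(tert-butyldimethylsilyloxymethyl)-2-methyloxiran-2-yl]propanal (C2–C7), via secondary ozonide 4 (not isolated)
Conditions: O3, CH2Cl2, −78 °C; then PPh3, −78 °C to rt
Reagents that add atoms: ozone, [O-][O+]=O
Why: Ozonolysis (Criegee mechanism) of the only alkene left, with reductive work-up of ozonide 4; epoxide and silyl ether are inert to ozone and phosphine at low temperature.

Step 4
Reactants: 5 C2–C7 epoxy aldehyde
Product: 7 ethyl (2E,4S)-4-(anilinooxy)-5-[(2S,3S)-3-(tert-butyldimethylsilyloxymethyl)-2-methyloxiran-2-yl]pent-2-enoate, via alpha-anilinooxy aldehyde 6 (not isolated)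
Conditions: PhNO, D-proline (20 mol %), DMSO, rt; then (EtO)2P(O)CH2CO2Et, LiCl, DBU, MeCN, 0 °C
Reagents that add atoms: nitrosobenzene, O=Nc1ccccc1; triethyl phosphonoacetate, CCOC(=O)CP(=O)(OCC)OCC
Why: Proline-catalysed α-aminoxylation followed by Horner–Wadsworth–Emmons olefination (Masamune–Roush conditions) in one flask: the enamine of 5 attacks the oxygen of nitrosobenzene that is hydrogen-bonded to the carboxylic acid of the catalyst, so C6 is set by the catalyst (D-proline gives 2S in 6) and not by the distant epoxide. The mild LiCl/DBU olefination should trap the configurationally labile aldehyde 6 at once as the E enoate.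

Step 5
Reactants: 7 gamma-anilinooxy enoate
Product: 9 (5R)-5-{[(2S,3S)-3-(tert-butyldimethylsilyloxymethyl)-2-methyloxiran-2-yl]methyl}dihydrofuran-2(3H)-one, via gamma-hydroxy ester 8 (not isolated)
Conditions: H2 (1 atm), 10 % Pd/C, EtOAc, rt; filter; PPTS (cat.), CH2Cl2, rt
Reagents that add atoms: none
Why: Catalytic hydrogenation saturates C7=C8 and hydrogenolyses the weak N–O bond, while the non-benzylic epoxide and the silyl ether should survive in a neutral aprotic solvent; the γ-hydroxy ester 8 then lactonises (5-exo-trig) under mild acid catalysis without touching C6.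

Step 6
Reactants: 9 gamma-substituted butyrolactone
Product: 11 (3S,5R)-3-methyl derivative of 9 (methyl trans to the C6 side chain), via lithium enolate 10 (not isolated)
Conditions: LDA, THF, −78 °C; MeI, −78 to −40 °C
Reagents that add atoms: lithium diisopropylamide, [Li]N(C(C)C)C(C)C (lithium stays in 10 only); iodomethane, CI
Why: Kinetic enolate alkylation of a γ-substituted butyrolactone: iodomethane approaches the nearly planar enolate 10 anti to the C6 side chain, so the C8 methyl group should end up trans to it, relayed from C6 by substrate control.

Step 7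
Reactants: 11 trans-methyl lactone
Product: 12 (3S,5R)-5-{[(2S,3S)-3-(tert-butyldimethylsilyloxymethyl)-2-methyloxiran-2-yl]methyl}-3-methyltetrahydrofuran-2-ol (C9 epimers)
Conditions: DIBAL-H (1.1 equiv), CH2Cl2, −78 °C; aq. Rochelle salt
Reagents that add atoms: none
Why: Partial reduction of a lactone with DIBAL-H: the tetrahedral aluminium alkoxide is stable at −78 °C and gives the lactol on work-up; the new C9 centre is a mixture that is erased in step 19.

Step 8
Reactants: 13 (R)-(−)-linalool
Product: 14 (R)-linalool triethylsilyl ether
Conditions: TESOTf, 2,6-lutidine, CH2Cl2, 0 °C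
Reagents that add atoms: triethylsilyl triflate, CC[Si](CC)(CC)OS(=O)(=O)C(F)(F)F
Why: A silyl triflate and a hindered pyridine silylate tertiary alcohols reliably; the ether is needed only to stop the C12 oxygen from capturing the activated C1=C15 alkene (cycloetherification) in step 14.

Step 9
Reactants: 14 (R)-linalool triethylsilyl ether
Product: 16 (3R)-3,7-dimethyl-3-(triethylsilyloxy)oct-6-en-1-ol, via B-alkyl-9-BBN adduct 15 (not isolated)
Conditions: 9-BBN, THF, 0 °C to rt; then aq. NaOH, H2O2, 0 °C
Reagents that add atoms: 9-borabicyclo[3.3.1]nonane, B1C2CCCC1CCC2 (stays in 15 only); hydrogen peroxide, OO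
Why: Brown hydroboration–oxidation: 9-BBN reacts with the monosubstituted vinyl group far faster than with the trisubstituted alkene and places boron on the terminal carbon C10; C12 is not involved and keeps its configuration.

Step 10
Reactants: 16 primary alcohol
Product: 17 S-[(3R)-3,7-dimethyl-3-(triethylsilyloxy)oct-6-enyl] ethanethioate
Conditions: PPh3, DIAD, AcSH, THF, 0 °C
Reagents that add atoms: thioacetic acid, CC(=O)S
Why: Mitsunobu reaction with an acidic sulfur pronucleophile, SN2 at the unhindered primary carbon C10.

Step 11
Reactants: 17 thioacetate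
Product: 18 (3R)-3,7-dimethyl-3-(triethylsilyloxy)oct-6-ene-1-thiol
Conditions: K2CO3 (0.2 equiv), degassed MeOH, 0 °C
Reagents that add atoms: none
Why: Base-catalysed methanolysis of the thioester, much faster than any attack on the silyl ether; exclusion of oxygen prevents disulfide formation.

Step 12
Reactants: 12 lactol; 18 thiol
Product: 19 open-chain 2-(alkylthio)tetrahydrofuran (C9–S–C10 thioacetal; C9 epimers)
Conditions: CSA (5 mol %), 4 Å MS, CH2Cl2, −20 °C
Reagents that add atoms: none
Why: Acid-catalysed thioacetalisation (the thioglycosidation reaction type): the lactol ionises readily to the five-membered oxocarbenium ion, which the soft thiol captures, whereas the epoxide is deactivated by the neighbouring C2–O bond and should not ionise with a catalytic sulfonic acid at low temperature. Both C9 epimers are usable.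

Step 13
Reactants: 19 thioacetal
Product: 20 open-chain 2-tetrahydrofuranyl alkyl sulfone
Conditions: (NH4)6Mo7O24·4H2O (10 mol %), 30 % H2O2, EtOH, 0 °C to rt
Reagents that add atoms: hydrogen peroxide, OO
Why: Molybdate-catalysed peroxide oxidation of sulfide to sulfone, the standard way to oxidise sulfur in the presence of trisubstituted alkenes, which react much more slowly with the peroxomolybdate.

Step 14
Reactants: 20 sulfone
Product: 21 C1 allylic chloride with C15=C16 methylidene (C1 epimers)
Conditions: NCS (1.1 equiv), PhSeCl (10 mol %), CH2Cl2, rt
Reagents that add atoms: N-chlorosuccinimide, O=C1CCC(=O)N1Cl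
Why: Selenium-catalysed ene-type allylic chlorination of a prenyl terminus: addition of the selenium electrophile to the only alkene and elimination with allylic transposition should give the secondary chloride at C1 and the C15=C16 methylidene; sulfone, epoxide and silyl ethers are not oxidised by NCS, and the C1 epimers converge in step 17.

Step 15
Reactants: 21 bis-silyl ether
Product: 22 chloro diol (C2–OH and C12–OH free)
Conditions: HF·pyridine, pyridine, THF, 0 °C to rt
Reagents that add atoms: none
Why: Fluoride-driven cleavage of both silyl ethers in a buffered, weakly acidic medium; basic fluoride sources are avoided because they would displace the allylic chloride.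

Step 16
Reactants: 22 chloro diol
Product: 23 alpha,beta-epoxy aldehyde (C2) with allylic chloride (C1)
Conditions: Dess–Martin periodinane, pyridine, CH2Cl2, 0 °C
Reagents that add atoms: none
Why: Dess–Martin oxidation stops at the aldehyde, cannot touch the tertiary C12 alcohol, and with pyridine as buffer should neither epimerise nor open the α,β-epoxy aldehyde.

Step 17
Reactants: 23 chloro aldehyde
Product: 25 15-membered cyclic sulfone with C2–OH and C1 isopropenyl group, via allylchromium(III) species 24 (not isolated)
Conditions: CrCl2 (10 equiv), NaI (cat.), 4 Å MS, THF, rt, slow addition, 2 mM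
Reagents that add atoms: chromium(II) chloride, Cl[Cr]Cl (chromium and chloride stay in 24 only)
Why: Nozaki–Hiyama–Kishi-type allylation, the classical closure of cembranoid rings, here to a 15-membered ring: Cr(II) inserts into the allylic C–Cl bond, the allylchromium(III) 24 settles with chromium on the primary carbon C16 and adds to the aldehyde through C1 in a six-membered transition state, which makes C1–C2 and leaves the isopropenyl group. Organochromium(III) reagents tolerate sulfones, epoxides and free tertiary alcohols, and the new centres C1 and C2 need no control because both become sp2 in step 21.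

Step 18
Reactants: 25 macrocyclic sulfone diol
Product: 26 C2 triethylsilyl ether of 25
Conditions: TESOTf (1.1 equiv), 2,6-lutidine, CH2Cl2, −78 °C
Reagents that add atoms: triethylsilyl triflate, CC[Si](CC)(CC)OS(=O)(=O)C(F)(F)F
Why: At low temperature the silyl triflate should silylate the secondary C2 alcohol before the tertiary C12 alcohol; the ether prevents a Payne rearrangement of the epoxy alcohol under the strongly basic conditions of step 19.

Step 19
Reactants: 26 15-membered 2-tetrahydrofuranyl alkyl sulfone
Product: 29 14-membered carbocycle with the (Z)-C9=C10 exocyclic enol ether, via C10-bromo sulfone 27 (not isolated), via episulfone 28 (not isolated)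
Conditions: KOH/Al2O3, BrCl2C–CCl2Br, t-BuOH–THF, 0 °C to rt
Reagents that add atoms: 1,2-dibromotetrachloroethane, ClC(Cl)(Br)C(Cl)(Cl)Br (bromine stays in 27 only)
Why: Ramberg–Bäcklund reaction in its in situ halogenation form, the reaction type that turns glycosyl sulfones into exo-glycals and macrocyclic sulfones into ring-contracted cycloalkenes. KOH deprotonates the sulfone next to sulfur, the carbanion takes Br+ from the dibromide to give 27, deprotonation at the other α-carbon is followed by 1,3-elimination of bromide (3-exo-tet) to episulfone 28, and cheletropic loss of SO2 gives C9=C10. The three-membered ring closure makes the C9–C10 bond and so converts the 15-membered thiacycle into the 14-membered carbocycle, without a C–C macrocyclisation, because both carbons are already held 1,3 on sulfur. Position: the alkene can form only between the two carbons that carried sulfur, so the endocyclic C8=C9 isomer, which would erase C8, is excluded by the mechanism, and the medium is never acidic. Geometry: no stereocentre is created and the new stereo-element is the double bond; SO2 loss is stereospecific, and the base-equilibrated episulfone should place C11 anti to the branched C8 (syn to the ring oxygen), which is also the arrangement with a transoid C8–C9=C10–C11 path in the ring, so allylic strain and ring strain both favour Z. The C9 epimers of 26 converge because C9 becomes planar. Chemoselectivity: the only C–H bonds acidic enough for KOH are those next to sulfur, the silylated C2 oxygen cannot start an epoxide migration, the C12 alkoxide has no electrophile within reach, and the dibromide ends as C2Cl4 and not as a carbene that could add to the new enol ether.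

Step 20
Reactants: 29 silyl ether
Product: 30 enol ether diol (C2–OH and C12–OH)
Conditions: TBAF, THF, 0 °C
Reagents that add atoms: none
Why: Fluoride cleavage of the triethylsilyl ether under non-acidic conditions, which the enol ether requires; at 0 °C the water content of the reagent should protonate the alkoxide before the epoxide can migrate.

Step 21
Reactants: 30 diol
Product: 32 12-O-deacetyl target (C2 ketone conjugated to C1=C15), via beta-gamma-unsaturated ketone 31 (not isolated)
Conditions: Dess–Martin periodinane, pyridine, CH2Cl2, 0 °C; aq. NaHCO3 wash; crude in toluene, DBU (0.5 equiv), rt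
Reagents that add atoms: none
Why: Buffered Dess–Martin oxidation of the secondary alcohol followed by base-catalysed conjugation: DBU removes the doubly activated C1–H of 31 and reprotonation of the dienolate at C16 gives the tetrasubstituted conjugated C1=C15 alkene, expected to be the thermodynamic isomer as in the isopulegone-to-pulegone isomerisation. All C1/C2 diastereomers converge to one compound.

Step 22
Reactants: 32 tertiary alcohol
Product: 33 target CNP0162736.1
Conditions: Ac2O, Et3N, DMAP, CH2Cl2, rt to 35 °C
Reagents that add atoms: acetic anhydride, CC(=O)OC(C)=O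
Why: DMAP-catalysed acylation (Steglich-type catalysis) of the tertiary alcohol through the N-acetylpyridinium ion; the conditions are non-acidic and too weakly basic to deconjugate the enone or open the epoxide, and C12 keeps its configuration because its C–O bond is not broken.

## Compound list

1 | geraniol | CC(C)=CCC/C(C)=C/CO | starting material
2 | (2S,3S)-2,3-epoxygeraniol | CC(C)=CCC[C@]1(C)O[C@H]1CO | intermediate
3 | TBS ether of 2 | CC(C)=CCC[C@]1(C)O[C@H]1CO[Si](C)(C)C(C)(C)C | intermediate
4 | secondary ozonide of 3 (not isolated) | CC1(C)OOC(CC[C@]2(C)O[C@H]2CO[Si](C)(C)C(C)(C)C)O1 | intermediate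
5 | C2–C7 epoxy aldehyde | O=CCC[C@]1(C)O[C@H]1CO[Si](C)(C)C(C)(C)C | intermediate
6 | (2S)-2-(anilinooxy) aldehyde (not isolated) | O=C[C@@H](ONc1ccccc1)C[C@]1(C)O[C@H]1CO[Si](C)(C)C(C)(C)C | intermediate
7 | ethyl (2E,4S)-4-(anilinooxy) enoate | CCOC(=O)/C=C/[C@@H](ONc1ccccc1)C[C@]1(C)O[C@H]1CO[Si](C)(C)C(C)(C)C | intermediate
8 | ethyl (4R)-4-hydroxy ester (not isolated) | CCOC(=O)CC[C@@H](O)C[C@]1(C)O[C@H]1CO[Si](C)(C)C(C)(C)C | intermediate
9 | (5R)-butyrolactone | O=C1CC[C@H](C[C@]2(C)O[C@H]2CO[Si](C)(C)C(C)(C)C)O1 | intermediate
10 | lithium enolate of 9 (not isolated) | [Li]OC1=CC[C@H](C[C@]2(C)O[C@H]2CO[Si](C)(C)C(C)(C)C)O1 | intermediate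
11 | (3S,5R)-3-methyl lactone, trans | O=C1[C@@H](C)C[C@H](C[C@]2(C)O[C@H]2CO[Si](C)(C)C(C)(C)C)O1 | intermediate
12 | (3S,5R)-lactol, C9 epimers | OC1O[C@@H](C[C@]2(C)O[C@H]2CO[Si](C)(C)C(C)(C)C)C[C@@H]1C | intermediate
13 | (R)-(−)-linalool | C=C[C@](C)(O)CCC=C(C)C | starting material
14 | (R)-linalool TES ether | C=C[C@](C)(O[Si](CC)(CC)CC)CCC=C(C)C | intermediate
15 | B-alkyl-9-BBN adduct (not isolated) | C1CC2CCCC(C1)B2CC[C@](C)(O[Si](CC)(CC)CC)CCC=C(C)C | intermediate
16 | (3R)-3,7-dimethyl-3-(triethylsilyloxy)oct-6-en-1-ol | OCC[C@](C)(O[Si](CC)(CC)CC)CCC=C(C)C | intermediate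
17 | C10 thioacetate | CC(=O)SCC[C@](C)(O[Si](CC)(CC)CC)CCC=C(C)C | intermediate
18 | C10 thiol | SCC[C@](C)(O[Si](CC)(CC)CC)CCC=C(C)C | intermediate
19 | open-chain C9–S–C10 thioacetal | CC(C)=CCC[C@@](C)(O[Si](CC)(CC)CC)CCSC1O[C@@H](C[C@]2(C)O[C@H]2CO[Si](C)(C)C(C)(C)C)C[C@@H]1C | intermediate
20 | open-chain sulfone | CC(C)=CCC[C@@](C)(O[Si](CC)(CC)CC)CCS(=O)(=O)C1O[C@@H](C[C@]2(C)O[C@H]2CO[Si](C)(C)C(C)(C)C)C[C@@H]1C | intermediate
21 | C1 allylic chloride | C=C(C)C(Cl)CC[C@@](C)(O[Si](CC)(CC)CC)CCS(=O)(=O)C1O[C@@H](C[C@]2(C)O[C@H]2CO[Si](C)(C)C(C)(C)C)C[C@@H]1C | intermediate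
22 | chloro diol | C=C(C)C(Cl)CC[C@@](C)(O)CCS(=O)(=O)C1O[C@@H](C[C@]2(C)O[C@H]2CO)C[C@@H]1C | intermediate
23 | chloro epoxy aldehyde | C=C(C)C(Cl)CC[C@@](C)(O)CCS(=O)(=O)C1O[C@@H](C[C@]2(C)O[C@H]2C=O)C[C@@H]1C | intermediate
24 | allylchromium(III) species (not isolated) | Cl[Cr](Cl)C/C(C)=C/CC[C@@](C)(O)CCS(=O)(=O)C1O[C@@H](C[C@]2(C)O[C@H]2C=O)C[C@@H]1C | intermediate
25 | 15-membered sulfone diol | O[C@@]1(C)CCS(=O)(=O)C2O[C@H](C[C@@H]2C)C[C@]2(C)O[C@H]2C(O)C(C(C)=C)CC1 | intermediate
26 | C2 TES ether of 25 | O[C@@]1(C)CCS(=O)(=O)C2O[C@H](C[C@@H]2C)C[C@]2(C)O[C@H]2C(O[Si](CC)(CC)CC)C(C(C)=C)CC1 | intermediate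
27 | C10-bromo sulfone (not isolated) | O[C@@]1(C)CC(Br)S(=O)(=O)C2O[C@H](C[C@@H]2C)C[C@]2(C)O[C@H]2C(O[Si](CC)(CC)CC)C(C(C)=C)CC1 | intermediate
28 | episulfone, C9-spiro thiirane 1,1-dioxide (not isolated) | O[C@@]1(C)CC2C3(O[C@H](C[C@@H]3C)C[C@]4(C)O[C@H]4C(O[Si](CC)(CC)CC)C(C(C)=C)CC1)S2(=O)=O | intermediate
29 | 14-membered (Z)-enol ether, C2 TES ether | O[C@@]1(C)C/C=C2\O[C@H](C[C@@H]2C)C[C@]2(C)O[C@H]2C(O[Si](CC)(CC)CC)C(C(C)=C)CC1 | intermediate
30 | enol ether diol | O[C@@]1(C)C/C=C2\O[C@H](C[C@@H]2C)C[C@]2(C)O[C@H]2C(O)C(C(C)=C)CC1 | intermediate
31 | β,γ-unsaturated epoxy ketone (not isolated) | O[C@@]1(C)C/C=C2\O[C@H](C[C@@H]2C)C[C@]2(C)O[C@H]2C(=O)C(C(C)=C)CC1 | intermediate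
32 | 12-O-deacetyl target | O[C@@]1(C)C/C=C2\O[C@H](C[C@@H]2C)C[C@]2(C)O[C@H]2C(=O)C(=C(C)C)CC1 | intermediate
33 | CNP0162736.1, (3R,4S,6R,8S,12R,9Z) | CC(=O)O[C@@]1(C)C/C=C2\O[C@H](C[C@@H]2C)C[C@]2(C)O[C@H]2C(=O)C(=C(C)C)CC1 | target

## Step count and least certain steps

Total step count: 22 (steps 1–7 to 12, steps 8–11 to 18, steps 12–22 after the union). Longest linear sequence: 18 (steps 1–7 and 12–22).

**Step 19 (key step).**
- *Most likely failure:* base-induced β-elimination of the sulfinate toward C8 may compete. This would open the thiacycle before halogenation and carbanion closure can occur.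
- *Other risks:* the 15-membered ring may hinder the W-shaped alignment needed for the 1,3-elimination. Incomplete equilibration of the episulfone may erode the Z selectivity.
- *Fallback:* sulfur stays as the linchpin, but the extrusion is taken out of the ring. The fallback sets out from 20 and comes back at 30.
  - Allylic oxidation of the prenyl terminus of 20 (SeO2 cat., t-BuOOH) should give the (E)-allylic alcohol F1.
  - The Ramberg–Bäcklund reaction is then run on this unconstrained open-chain sulfone to give the open-chain Z enol ether F2.
  - Boc2O/DMAP converts the allylic alcohol into the tert-butyl carbonate F3.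
  - TBAF removes both silyl groups to give the diol F4.
  - Buffered Dess–Martin oxidation gives the epoxy aldehyde F5.
  - The ring is closed at C1–C2 under neutral conditions by palladium-catalysed umpolung (Pd(PPh3)4, InI, high dilution). The allylindium adds through C1 and gives 30.

**Step 17.**
- *Failure modes:* single-electron reduction and opening of the α,β-epoxy aldehyde by excess Cr(II) may outrun C–C bond formation. Intermolecular addition may compete with ring closure.
- *Fallback:* the low-valent metal is replaced by a preformed, redox-neutral allyl donor. The fallback sets out from 22 and comes back at 25.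
  - Palladium-catalysed borylation of the allylic chloride (Pd2(dba)3, B2pin2) should give the (E)-allylboronate diol F6.
  - Dess–Martin oxidation gives the boronate aldehyde F7.
  - On warming at high dilution, F7 closes by intramolecular allylboration through a chair transition state at C1.
  - Mild hydrolysis of the borate gives 25.

**Step 12.**
- *Failure modes:* the acid may promote opening of the epoxide by the thiol. Reversible proton loss from the oxocarbenium ion may epimerise C8.
- *Fallback:* the C–S bond is made at the other carbon and under basic conditions. The fallback sets out from 12 and 16 and comes back at 19.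
  - A Mitsunobu reaction of lactol 12 with thioacetic acid should give the anomeric thioacetate F8.
  - An Appel iodination of 16 (I2, PPh3, imidazole) gives the primary iodide F9.
  - Diethylamine in DMF cleaves the thioester in situ, and the anomeric thiolate alkylates F9 at C10 to give 19.

**Step 21.**
- *Failure modes:* the base-mediated migration may stop at an unfavourable equilibrium, because the tetrasubstituted enone is twisted out of conjugation. Prolonged base contact may degrade the epoxy ketone.
- *Fallback:* the equilibrium is replaced by an irreversible E1cB elimination. The fallback sets out from 26 and comes back at 33.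
  - Mukaiyama hydration of the isopropenyl group of 26 (Mn(dpm)3 cat., PhSiH3, O2), done while no enol ether is present, should give the C15 tertiary alcohol F10.
  - The Ramberg–Bäcklund reaction gives the enol ether F11.
  - TBAF gives the triol F12.
  - Dess–Martin oxidation gives the β-hydroxy ketone F13.
  - Ac2O/DMAP acetylates both tertiary alcohols to give the diacetate F14.
  - DBU expels the C15 acetate through the C1 enolate, which can give only the conjugated C1=C15 alkene, that is 33.

## Further compounds

F1 | step 19 | open-chain sulfone (E)-C16 allylic alcohol | OC/C(C)=C/CC[C@@](C)(O[Si](CC)(CC)CC)CCS(=O)(=O)C1O[C@@H](C[C@]2(C)O[C@H]2CO[Si](C)(C)C(C)(C)C)C[C@@H]1C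
F2 | step 19 | open-chain (Z)-enol ether allylic alcohol | OC/C(C)=C/CC[C@@](C)(O[Si](CC)(CC)CC)C/C=C1\O[C@@H](C[C@]2(C)O[C@H]2CO[Si](C)(C)C(C)(C)C)C[C@@H]1C
F3 | step 19 | allylic tert-butyl carbonate | CC(C)(C)OC(=O)OC/C(C)=C/CC[C@@](C)(O[Si](CC)(CC)CC)C/C=C1\O[C@@H](C[C@]2(C)O[C@H]2CO[Si](C)(C)C(C)(C)C)C[C@@H]1C
F4 | step 19 | carbonate diol | CC(C)(C)OC(=O)OC/C(C)=C/CC[C@@](C)(O)C/C=C1\O[C@@H](C[C@]2(C)O[C@H]2CO)C[C@@H]1C
F5 | step 19 | carbonate epoxy aldehyde | CC(C)(C)OC(=O)OC/C(C)=C/CC[C@@](C)(O)C/C=C1\O[C@@H](C[C@]2(C)O[C@H]2C=O)C[C@@H]1C
F6 | step 17 | (E)-allylboronate diol | CC1(C)OB(C/C(C)=C/CC[C@@](C)(O)CCS(=O)(=O)C2O[C@@H](C[C@]3(C)O[C@H]3CO)C[C@@H]2C)OC1(C)C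
F7 | step 17 | allylboronate epoxy aldehyde | CC1(C)OB(C/C(C)=C/CC[C@@](C)(O)CCS(=O)(=O)C2O[C@@H](C[C@]3(C)O[C@H]3C=O)C[C@@H]2C)OC1(C)C
F8 | step 12 | anomeric (C9) thioacetate | CC(=O)SC1O[C@@H](C[C@]2(C)O[C@H]2CO[Si](C)(C)C(C)(C)C)C[C@@H]1C
F9 | step 12 | C10 primary iodide | ICC[C@](C)(O[Si](CC)(CC)CC)CCC=C(C)C
F10 | step 21 | macrocyclic sulfone C15 tertiary alcohol | O[C@@]1(C)CCS(=O)(=O)C2O[C@H](C[C@@H]2C)C[C@]2(C)O[C@H]2C(O[Si](CC)(CC)CC)C(C(C)(C)O)CC1
F11 | step 21 | (Z)-enol ether C15 tertiary alcohol | O[C@@]1(C)C/C=C2\O[C@H](C[C@@H]2C)C[C@]2(C)O[C@H]2C(O[Si](CC)(CC)CC)C(C(C)(C)O)CC1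
F12 | step 21 | enol ether triol | O[C@@]1(C)C/C=C2\O[C@H](C[C@@H]2C)C[C@]2(C)O[C@H]2C(O)C(C(C)(C)O)CC1
F13 | step 21 | β-hydroxy epoxy ketone | O[C@@]1(C)C/C=C2\O[C@H](C[C@@H]2C)C[C@]2(C)O[C@H]2C(=O)C(C(C)(C)O)CC1
F14 | step 21 | C12,C15 diacetate | CC(=O)O[C@@]1(C)C/C=C2\O[C@H](C[C@@H]2C)C[C@]2(C)O[C@H]2C(=O)C(C(C)(C)OC(C)=O)CC1
A1 | alternative 1 | 14-membered cycloalkynol | CC(=O)O[C@@]1(C)CC#C[C@@H](C)C[C@@H](O)C[C@]2(C)O[C@H]2C(=O)C(=C(C)C)CC1
A2 | alternative 2 | C10 organolithium | [Li]CC[C@](C)(O[Si](CC)(CC)CC)CCC=C(C)C
A3 | alternative 2 | C9 hemiketal | CC(C)=CCC[C@@](C)(O[Si](CC)(CC)CC)CCC1(O)O[C@@H](C[C@]2(C)O[C@H]2CO[Si](C)(C)C(C)(C)C)C[C@@H]1C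
A4 | alternative 3 | open-chain (E)-enoyl chloride | CC(C)=CCC[C@@](C)(OC(C)=O)CC#C[C@@H](C)C[C@@H](O[Si](C)(C)C(C)(C)C)C/C(C)=C/C(Cl)=O
A5 | alternative 3 | 14-membered β-chloro ketone | CC(=O)O[C@@]1(C)CC#C[C@@H](C)C[C@@H](O[Si](C)(C)C(C)(C)C)C/C(C)=C/C(=O)C(C(C)(C)Cl)CC1
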